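**Plan** (atom numbers are labdane numbers of the target: ring A = C10, C1, C2, C3, C4, C5; ring B = C5 to C10; side chain C11 to C16)

- Cuts: acetate; C12–C13 (B-alkyl Suzuki coupling with a bromobutenolide); C11–C12 and C9–O (vinyl carbinol from the 9α,11-epoxide of a C9 methylidene); then the decalin-6,9-dione is cut at C5–C6 and at C3–C4, which leads back to a cyclopentane (C10, C1, C2, C3, C5) carrying an isopropylidene group (C4) and a keto aldehyde chain (C9 to C6).
- Enabling feature: the gem-dimethyl carbon C4 lies next to ring-fusion carbon C5, and C5 lies next to oxygen-bearing C6. C4 can therefore stand outside a five-membered ring as a tertiary cation, C3 can migrate to it, and the charge that then sits on C5 (no hydrogen on C4 or C10) can only be discharged from C6, which becomes a carbonyl carbon.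
- Forward order: cyclopentane with quaternary C10 first; chain C9–C6 added by crotylation; one Lewis-acid step closes ring B (C5–C6) and enlarges the five-membered ring to ring A; then C9 methylidene, C6 carbinol, epoxide, vinyl carbinol, butenolide, acetate.
- Stereochemistry: C10 from the chiral phase-transfer catalyst in step 1, relayed to all others: C5 and C8 by base equilibration next to the two ketones, C6 by thermodynamic dissolving-metal reduction (equatorial OH), C9 by epoxidation anti to the axial C10 methyl.

Key step: step 8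

Remark 1: stereocentres that later become planar or are equilibrated (chain carbons of 9, 12, 13 and 14; the carbinol and C-methyl carbons of 15) are carried as mixtures, and their SMILES bear no descriptor at those atoms.
Remark 2: the sense of induction in step 1 is assigned by analogy with alkylations by the same catalyst class; should the first run show the opposite sense, the antipodal catalyst is used.

Step 1
Reactants: 1 tert-butyl 2-oxocyclopentane-1-carboxylate; 2 iodomethane
Product: 3 tert-butyl (1S)-1-methyl-2-oxocyclopentane-1-carboxylate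
Conditions: MeI, Cs2CO3, (11bR)-4,4-dibutyl-2,6-bis(3,4,5-trifluorophenyl)-4,5-dihydro-3H-dinaphtho[2,1-c:1',2'-e]azepinium bromide (2 mol %), toluene, −40 °C
Reagents that add atoms: iodomethane CI
Why: Asymmetric phase-transfer alkylation of a cyclic β-keto ester, in which the chiral ammonium enolate ion pair exposes one face to MeI, so the quaternary centre (future C10) is set by the catalyst.

Step 2
Reactants: 3 tert-butyl (1S)-1-methyl-2-oxocyclopentane-1-carboxylate; 4 acetone
Product: 5 tert-butyl (1S)-1-methyl-2-(propan-2-ylidene)cyclopentane-1-carboxylate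
Conditions: TiCl4, Zn, pyridine, THF, reflux; 3 and acetone (6 equiv) added slowly
Reagents that add atoms: acetone CC(C)=O
Why: Mixed McMurry reductive coupling with an excess of the small ketone should turn the ring carbonyl into the tetrasubstituted isopropylidene alkene (future C5=C4) while the quaternary centre and the hindered tert-butyl ester stay untouched.

Step 3
Reactants: 5 tert-butyl (1S)-1-methyl-2-(propan-2-ylidene)cyclopentane-1-carboxylate
Product: 6 [(1S)-1-methyl-2-(propan-2-ylidene)cyclopentyl]methanol
Conditions: LiAlH4, Et2O, 0 °C to reflux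
Reagents that add atoms: none
Why: Hydride reduction of an ester to the primary alcohol, which forms no stereocentre and leaves the isolated alkene alone.

Step 4
Reactants: 6 [(1S)-1-methyl-2-(propan-2-ylidene)cyclopentyl]methanol
Product: 7 (1S)-1-methyl-2-(propan-2-ylidene)cyclopentane-1-carbaldehyde
Conditions: Dess–Martin periodinane, pyridine, CH2Cl2, 0 to 25 °C
Reagents that add atoms: none
Why: Dess–Martin oxidation of a primary alcohol to an aldehyde that has no α-hydrogen and so can neither epimerise nor move into conjugation.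

Step 5
Reactants: 7 (1S)-1-methyl-2-(propan-2-ylidene)cyclopentane-1-carbaldehyde; 8 (E)-1-bromobut-2-ene
Product: 9 2-methyl-1-[(1S)-1-methyl-2-(propan-2-ylidene)cyclopentyl]but-3-en-1-ol (chain diastereomers)
Conditions: Zn dust, THF/sat. aq. NH4Cl, 0 to 25 °C
Reagents that add atoms: (E)-1-bromobut-2-ene C/C=C/CBr
Why: Barbier crotylation, in which the allylzinc reacts at its γ-carbon through a six-membered transition state to give the branched homoallylic alcohol; the two new centres (future C9 and C8) need no control because both are later made planar or equilibrated.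

Step 6
Reactants: 9 2-methyl-1-[(1S)-1-methyl-2-(propan-2-ylidene)cyclopentyl]but-3-en-1-ol; 10 9-borabicyclo[3.3.1]nonane (9-BBN); 11 hydrogen peroxide
Product: 13 3-methyl-4-[(1S)-1-methyl-2-(propan-2-ylidene)cyclopentyl]butane-1,4-diol (chain diastereomers), via alkylborane 12 (not isolated)
Conditions: 9-BBN (3 equiv), THF, 0 to 25 °C; then NaOH, H2O2, 0 °C
Reagents that add atoms: hydrogen peroxide OO; 9-BBN [H]B1C2CCCC1CCC2 (boryl group of 12 only)
Why: Brown hydroboration–oxidation, in which the bulky borane adds only to the monosubstituted alkene with anti-Markovnikov orientation and leaves the tetrasubstituted alkene alone.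

Step 7
Reactants: 13 3-methyl-4-[(1S)-1-methyl-2-(propan-2-ylidene)cyclopentyl]butane-1,4-diol
Product: 14 3-methyl-4-[(1S)-1-methyl-2-(propan-2-ylidene)cyclopentyl]-4-oxobutanal (C3 epimers)
Conditions: (COCl)2, DMSO, CH2Cl2, −78 °C; Et3N, −78 to 0 °C
Reagents that add atoms: none
Why: Swern oxidation activates both hydroxyls before the base is added, so the 1,4-diol should go to the keto aldehyde without passing through a lactol that would be oxidised to a lactone.

Step 8
Reactants: 14 3-methyl-4-[(1S)-1-methyl-2-(propan-2-ylidene)cyclopentyl]-4-oxobutanal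
Product: 16 (2R,4aS,8aS)-2,5,5,8a-tetramethyloctahydronaphthalene-1,4-dione, via ene adduct 15 (not isolated)
Conditions: SnCl4 (1.5 equiv), CH2Cl2, −78 to 0 °C; aq. NaHCO3; then NaOMe (cat.), MeOH, 25 °C
Reagents that add atoms: none
Why: Proposed new method: SnCl4 activates the aldehyde (C6), the tetrasubstituted alkene attacks it through C5 in a 6-exo closure of ring B (the topology of the citronellal-to-isopulegol carbonyl-ene/Prins cyclization) and the charge lands on C4, a tertiary carbon outside the five-membered ring; proton loss to the ene adduct 15 is reversible under the tin-bound Brønsted acid. A 1,2-shift of C3 from C5 to C4 then enlarges the cyclopentane (C10, C1, C2, C3, C5) to ring A, and the C5 cation so formed is discharged by a 1,2-hydride shift from the carbinol carbon C6 to give the C6 ketone, which makes the sequence irreversible. The closest known reaction types are the Prins–pinacol cascade, in which a Prins closure is followed by a 1,2-alkyl shift that ends in a carbonyl group, and the acid-induced Wagner–Meerwein enlargement of a cyclopentylcarbinyl cation to a cyclohexyl cation. C10 is carried unchanged from 14, whereas C5 (created by the hydride shift) and C8 each lie α to a ketone and should be equilibrated by NaOMe to the trans ring fusion and the equatorial 8-methyl. The step needs C3 to migrate in preference to C10 or C6: migration of C10 would put the cation at a bridgehead of a bicyclo[4.3.1] skeleton next to the C9 carbonyl, and migration of C6 would enlarge ring B to seven members without relief of cyclopentane strain. It also needs six-ring closure at C5 and not seven-ring closure at C4, which the four-atom tether favours.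

Step 9
Reactants: 16 (2R,4aS,8aS)-2,5,5,8a-tetramethyloctahydronaphthalene-1,4-dione; 17 chlorotrimethylsilane; 18 methyltriphenylphosphonium bromide
Product: 21 (3R,4aS,8aS)-3,4a,8,8-tetramethyl-4-methylideneoctahydronaphthalen-1(2H)-one, via silyl enol ether 19 (not isolated), via methylidene silyl enol ether 20 (not isolated)
Conditions: LDA, TMSCl, THF, −78 °C; crude 19, Ph3P=CH2 (from 18, KOtBu), toluene, 25 to 80 °C; then K2CO3 (cat.), MeOH, 25 °C
Reagents that add atoms: methyltriphenylphosphonium bromide C[P+](c1ccccc1)(c1ccccc1)c1ccccc1.[Br-]; chlorotrimethylsilane C[Si](C)(C)Cl (silyl group of 19 and 20 only, lost again in this step)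
Why: Kinetic deprotonation at the only α-methylene (C7) masks the C6 ketone as its silyl enol ether, so the Wittig methylenation should take place at C9 alone and mild methanolysis returns the C6 ketone; no stereocentre is formed and the 8-methyl stays equatorial.

Step 10
Reactants: 21 (3R,4aS,8aS)-3,4a,8,8-tetramethyl-4-methylideneoctahydronaphthalen-1(2H)-one
Product: 22 (1S,3R,4aS,8aS)-3,4a,8,8-tetramethyl-4-methylidenedecahydronaphthalen-1-ol
Conditions: Li, NH3(l), THF, EtOH, −78 to −33 °C; NH4Cl
Reagents that add atoms: none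
Why: Dissolving-metal reduction of a hindered cyclohexanone should give the more stable equatorial alcohol (6α-OH), because an axial 6β-oxygen would be syn-axial to both the C10 methyl and the 4β-methyl; the isolated alkene is not reduced.

Step 11
Reactants: 22 (1S,3R,4aS,8aS)-3,4a,8,8-tetramethyl-4-methylidenedecahydronaphthalen-1-ol; 23 3-chloroperoxybenzoic acid
Product: 24 (1R,2R,4S,4aS,8aS)-2,5,5,8a-tetramethyloctahydro-2H-spiro[naphthalene-1,2'-oxiran]-4-ol
Conditions: mCPBA, CH2Cl2, −20 to 0 °C
Reagents that add atoms: 3-chloroperoxybenzoic acid OOC(=O)c1cccc(Cl)c1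
Why: Prilezhaev epoxidation of the 1,1-disubstituted alkene should occur from the α face, since the β face is covered by the axial C10 methyl next to C9, so the oxygen ends α on C9.

Step 12
Reactants: 24 (1R,2R,4S,4aS,8aS)-2,5,5,8a-tetramethyloctahydro-2H-spiro[naphthalene-1,2'-oxiran]-4-ol; 25 trimethylsulfonium iodide
Product: 26 (1R,2R,4S,4aS,8aS)-1-ethenyl-2,5,5,8a-tetramethyldecahydronaphthalene-1,4-diol
Conditions: Me3S+ I− (5 equiv), n-BuLi, THF, −10 to 25 °C
Reagents that add atoms: trimethylsulfonium iodide C[S+](C)C.[I-]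
Why: Sulfonium-ylide homologation of an epoxide to the one-carbon-longer allylic alcohol (Corey–Chaykovsky-type ylide), in which the ylide opens the epoxide at its CH2 carbon (C11) and the resulting sulfonium salt eliminates dimethyl sulfide, so the C9–O bond and its α configuration stay untouched.

Step 13
Reactants: 26 (1R,2R,4S,4aS,8aS)-1-ethenyl-2,5,5,8a-tetramethyldecahydronaphthalene-1,4-diol; 10 9-borabicyclo[3.3.1]nonane (9-BBN); 27 3-bromofuran-2(5H)-one
Product: 29 3-{2-[(1R,2R,4S,4aS,8aS)-1,4-dihydroxy-2,5,5,8a-tetramethyldecahydronaphthalen-1-yl]ethyl}furan-2(5H)-one, via alkylborane 28 (not isolated)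
Conditions: 9-BBN (4 equiv), THF, 25 °C; then 27, [1,1'-bis(diphenylphosphino)ferrocene]dichloropalladium PdCl2(dppf) (5 mol %), AsPh3, aq. K3PO4, DMF, 25 °C
Reagents that add atoms: 3-bromofuran-2(5H)-one O=C1OCC=C1Br; 9-BBN [H]B1C2CCCC1CCC2 (boryl group of 28 only)
Why: Hydroboration places boron on the terminal carbon (C12) and the B-alkyl Suzuki–Miyaura coupling, a type established for α-halo enones and enoates, then joins C12 to the α-carbon of the bromobutenolide without touching any stereocentre.

Step 14
Reactants: 29 3-{2-[(1R,2R,4S,4aS,8aS)-1,4-dihydroxy-2,5,5,8a-tetramethyldecahydronaphthalen-1-yl]ethyl}furan-2(5H)-one; 30 acetic anhydride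
Product: 31 (1S,3R,4R,4aS,8aS)-4-hydroxy-3,4a,8,8-tetramethyl-4-[2-(2-oxo-2,5-dihydrofuran-3-yl)ethyl]decahydronaphthalen-1-yl acetate
Conditions: Ac2O, pyridine, DMAP (cat.), CH2Cl2, 0 to 25 °C
Reagents that add atoms: acetic anhydride CC(=O)OC(C)=O
Why: DMAP-catalysed acylation should acetylate the secondary equatorial C6 hydroxyl, while the tertiary C9 hydroxyl between C10 and C8 does not react.

**Compound list**

1 | tert-butyl 2-oxocyclopentane-1-carboxylate | CC(C)(C)OC(=O)C1CCCC1=O | starting material
2 | iodomethane | CI | starting material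
3 | tert-butyl (1S)-1-methyl-2-oxocyclopentane-1-carboxylate | CC(C)(C)OC(=O)[C@@]1(C)CCCC1=O | intermediate
4 | acetone | CC(C)=O | starting material
5 | tert-butyl (1S)-1-methyl-2-(propan-2-ylidene)cyclopentane-1-carboxylate | CC(C)(C)OC(=O)[C@@]1(C)CCCC1=C(C)C | intermediate
6 | [(1S)-1-methyl-2-(propan-2-ylidene)cyclopentyl]methanol | OC[C@@]1(C)CCCC1=C(C)C | intermediate
7 | (1S)-1-methyl-2-(propan-2-ylidene)cyclopentane-1-carbaldehyde | O=C[C@@]1(C)CCCC1=C(C)C | intermediate
8 | (E)-1-bromobut-2-ene | C/C=C/CBr | starting material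
9 | 2-methyl-1-[(1S)-1-methyl-2-(propan-2-ylidene)cyclopentyl]but-3-en-1-ol (chain diastereomers) | C=CC(C)C(O)[C@@]1(C)CCCC1=C(C)C | intermediate
10 | 9-borabicyclo[3.3.1]nonane (9-BBN) | [H]B1C2CCCC1CCC2 | starting material
11 | hydrogen peroxide | OO | starting material
12 | 4-(9-borabicyclo[3.3.1]nonan-9-yl)-2-methyl-1-[(1S)-1-methyl-2-(propan-2-ylidene)cyclopentyl]butan-1-ol (not isolated) | CC(CCB1C2CCCC1CCC2)C(O)[C@@]1(C)CCCC1=C(C)C | intermediate
13 | 3-methyl-4-[(1S)-1-methyl-2-(propan-2-ylidene)cyclopentyl]butane-1,4-diol (chain diastereomers) | OCCC(C)C(O)[C@@]1(C)CCCC1=C(C)C | intermediate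
14 | 3-methyl-4-[(1S)-1-methyl-2-(propan-2-ylidene)cyclopentyl]-4-oxobutanal (C3 epimers) | O=CCC(C)C(=O)[C@@]1(C)CCCC1=C(C)C | intermediate
15 | (3aS,7aS)-7-hydroxy-3a,5-dimethyl-7a-(prop-1-en-2-yl)octahydro-4H-inden-4-one (C5 and C7 epimers; ene adduct, not isolated) | CC(=C)[C@@]12CCC[C@]1(C)C(=O)C(C)CC2O | intermediate
16 | (2R,4aS,8aS)-2,5,5,8a-tetramethyloctahydronaphthalene-1,4-dione | O=C1C[C@@H](C)C(=O)[C@@]2(C)CCCC(C)(C)[C@H]12 | intermediate
17 | chlorotrimethylsilane | C[Si](C)(C)Cl | starting material
18 | methyltriphenylphosphonium bromide | C[P+](c1ccccc1)(c1ccccc1)c1ccccc1.[Br-] | starting material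
19 | (2R,4aS,8aS)-2,5,5,8a-tetramethyl-4-[(trimethylsilyl)oxy]-4a,5,6,7,8,8a-hexahydronaphthalen-1(2H)-one (not isolated) | C[Si](C)(C)OC1=C[C@@H](C)C(=O)[C@@]2(C)CCCC(C)(C)[C@H]12 | intermediate
20 | trimethyl{[(3R,4aS,8aS)-3,4a,8,8-tetramethyl-4-methylidene-3,4,4a,5,6,7,8,8a-octahydronaphthalen-1-yl]oxy}silane (not isolated) | C[Si](C)(C)OC1=C[C@@H](C)C(=C)[C@@]2(C)CCCC(C)(C)[C@H]12 | intermediate
21 | (3R,4aS,8aS)-3,4a,8,8-tetramethyl-4-methylideneoctahydronaphthalen-1(2H)-one | O=C1C[C@@H](C)C(=C)[C@@]2(C)CCCC(C)(C)[C@H]12 | intermediate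
22 | (1S,3R,4aS,8aS)-3,4a,8,8-tetramethyl-4-methylidenedecahydronaphthalen-1-ol | O[C@H]1C[C@@H](C)C(=C)[C@@]2(C)CCCC(C)(C)[C@H]12 | intermediate
23 | 3-chloroperoxybenzoic acid | OOC(=O)c1cccc(Cl)c1 | starting material
24 | (1R,2R,4S,4aS,8aS)-2,5,5,8a-tetramethyloctahydro-2H-spiro[naphthalene-1,2'-oxiran]-4-ol | O[C@H]1C[C@@H](C)[C@]2(CO2)[C@@]3(C)CCCC(C)(C)[C@H]13 | intermediate
25 | trimethylsulfonium iodide | C[S+](C)C.[I-] | starting material
26 | (1R,2R,4S,4aS,8aS)-1-ethenyl-2,5,5,8a-tetramethyldecahydronaphthalene-1,4-diol | O[C@H]1C[C@@H](C)[C@](O)(C=C)[C@@]2(C)CCCC(C)(C)[C@H]12 | intermediate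
27 | 3-bromofuran-2(5H)-one | O=C1OCC=C1Br | starting material
28 | (1R,2R,4S,4aS,8aS)-1-[2-(9-borabicyclo[3.3.1]nonan-9-yl)ethyl]-2,5,5,8a-tetramethyldecahydronaphthalene-1,4-diol (not isolated) | O[C@H]1C[C@@H](C)[C@](O)(CCB2C3CCCC2CCC3)[C@@]2(C)CCCC(C)(C)[C@H]12 | intermediate
29 | 3-{2-[(1R,2R,4S,4aS,8aS)-1,4-dihydroxy-2,5,5,8a-tetramethyldecahydronaphthalen-1-yl]ethyl}furan-2(5H)-one | O[C@H]1C[C@@H](C)[C@](O)(CCC2=CCOC2=O)[C@@]2(C)CCCC(C)(C)[C@H]12 | intermediate
30 | acetic anhydride | CC(=O)OC(C)=O | starting material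
31 | (1S,3R,4R,4aS,8aS)-4-hydroxy-3,4a,8,8-tetramethyl-4-[2-(2-oxo-2,5-dihydrofuran-3-yl)ethyl]decahydronaphthalen-1-yl acetate | CC(=O)O[C@H]1C[C@@H](C)[C@](O)(CCC2=CCOC2=O)[C@@]2(C)CCCC(C)(C)[C@H]12 | target

**Totals:** 14 steps; longest linear sequence 14 steps (fully linear from 1).

**Steps most likely to fail**

Step 8 (the labelled step). The tertiary cation may be quenched by proton loss or by an intramolecular hydride transfer before the ring enlarges, and the 1,4-keto aldehyde may cyclodehydrate to a furan under the Lewis acid. The fallback separates bond formation from ionisation and uses known reaction types. It sets out from 14: Me2AlCl in CH2Cl2 at −78 °C should give the type 1 carbonyl-ene adduct 15, which is now isolated. HCl in Et2O adds across its isopropenyl group to give the tertiary chloride (3aS,7aS)-7a-(2-chloropropan-2-yl)-7-hydroxy-3a,5-dimethyloctahydro-4H-inden-4-one F1. AgSbF6 with 2,6-di-tert-butylpyridine in CH2Cl2 at −40 °C ionises the chloride irreversibly, so the Wagner–Meerwein enlargement and the hydride shift run without a free Lewis acid; NaOMe in MeOH then equilibrates the product, and the route is rejoined at 16.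

Step 2. Pinacol formation, simple reduction of the hindered ketone or self-coupling of acetone may outrun the cross-coupling. The fallback builds the alkene by addition, elimination and 1,4-hydrogenation. It sets out from 3: isopropenylmagnesium bromide with CeCl3 in THF at −78 °C should give tert-butyl (1S)-2-hydroxy-1-methyl-2-(prop-1-en-2-yl)cyclopentane-1-carboxylate F2. Burgess reagent, for which the only β-hydrogens lie on the ring CH2, should give the diene tert-butyl (1S)-1-methyl-2-(prop-1-en-2-yl)cyclopent-2-ene-1-carboxylate F3. 1,4-Addition of H2 across the s-cis diene with (η6-naphthalene)tricarbonylchromium, Cr(CO)3(C10H8), puts the double bond in the tetrasubstituted exocyclic position, and the route is rejoined at 5.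

Step 9. Site selectivity between the two ring ketones may be lost through incomplete or misdirected enolisation, so that olefination also reaches C6. The fallback tells the two positions apart at the alcohol stage. It sets out from 16: Li in NH3 reduces both ketones to the diequatorial diol (1S,2R,4S,4aS,8aS)-2,5,5,8a-tetramethyldecahydronaphthalene-1,4-diol F4. Ac2O in pyridine at 0 °C should acetylate the C6 hydroxyl and leave the C9 hydroxyl, which sits between the quaternary C10 and the methyl-bearing C8, to give (1S,3R,4S,4aS,8aS)-4-hydroxy-3,4a,8,8-tetramethyldecahydronaphthalen-1-yl acetate F5. Dess–Martin oxidation gives (1S,3R,4aS,8aS)-3,4a,8,8-tetramethyl-4-oxodecahydronaphthalen-1-yl acetate F6. Takai–Lombardo methylenation (Zn, CH2Br2, TiCl4), which tolerates esters, gives (1S,3R,4aS,8aS)-3,4a,8,8-tetramethyl-4-methylidenedecahydronaphthalen-1-yl acetate F7. K2CO3 in MeOH removes the acetate, and the route is rejoined at 22.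

Further compounds
F1 | step 8 | (3aS,7aS)-7a-(2-chloropropan-2-yl)-7-hydroxy-3a,5-dimethyloctahydro-4H-inden-4-one (C5 and C7 epimers) | CC(C)(Cl)[C@@]12CCC[C@]1(C)C(=O)C(C)CC2O
F2 | step 2 | tert-butyl (1S)-2-hydroxy-1-methyl-2-(prop-1-en-2-yl)cyclopentane-1-carboxylate (carbinol epimers) | CC(=C)C1(O)CCC[C@]1(C)C(=O)OC(C)(C)C
F3 | step 2 | tert-butyl (1S)-1-methyl-2-(prop-1-en-2-yl)cyclopent-2-ene-1-carboxylate | CC(=C)C1=CCC[C@]1(C)C(=O)OC(C)(C)C
F4 | step 9 | (1S,2R,4S,4aS,8aS)-2,5,5,8a-tetramethyldecahydronaphthalene-1,4-diol | O[C@H]1C[C@@H](C)[C@H](O)[C@@]2(C)CCCC(C)(C)[C@H]12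
F5 | step 9 | (1S,3R,4S,4aS,8aS)-4-hydroxy-3,4a,8,8-tetramethyldecahydronaphthalen-1-yl acetate | CC(=O)O[C@H]1C[C@@H](C)[C@H](O)[C@@]2(C)CCCC(C)(C)[C@H]12
F6 | step 9 | (1S,3R,4aS,8aS)-3,4a,8,8-tetramethyl-4-oxodecahydronaphthalen-1-yl acetate | CC(=O)O[C@H]1C[C@@H](C)C(=O)[C@@]2(C)CCCC(C)(C)[C@H]12
F7 | step 9 | (1S,3R,4aS,8aS)-3,4a,8,8-tetramethyl-4-methylidenedecahydronaphthalen-1-yl acetate | CC(=O)O[C@H]1C[C@@H](C)C(=C)[C@@]2(C)CCCC(C)(C)[C@H]12
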